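**Retrosynthetic overview**
- The target comes from its C5 epimer mixture by kinetic enolate protonation. Ring B is cut at C7–C7a (intramolecular Claisen-type acylation) and at the enol ether O1–C7a=C7 (cyclodehydration), which leads back to a γ-lactone (ring A) carrying a 1,3-dimethoxyacetone side chain.
- The side chain (C4–C5 bond) and the allyl group on the quaternary C3a go back to an α-methylene-γ-butyrolactone, a hydrazone aza-enolate and allyl bromide.
- Key disconnection: the C3–C3a bond of the lactone. It is made by 5-exo cyclisation of a β-acyloxy benzylic radical, generated from a benzylic C–H bond of a 3-chloroacrylate ester; HCl is then lost.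
- The ester goes back to (R)-propylene oxide (source of C2 and O1), an aryl Grignard reagent from 4-bromophenol, and (E)-3-chloroacrylic acid.
- Ring A is formed first (as the lactone), ring B second. C2 comes from the chiral pool, C3 and C3a are set by substrate control, C5 is set last.

Assumption: (R)-propylene oxide, (E)-3-chloroacrylic acid and 1,3-dimethoxypropan-2-one are bought; atoms are numbered as in the target benzofuranone (O1, C2, C3, C3a, C4–C7, C7a).

**Step 1**
Reactants: 1 4-bromophenol
Product: 2 4-bromo-2,6-diiodophenol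
Conditions: I2 (1.1 equiv), 30% aq. H2O2 (2.5 equiv), H2O, 50 °C
Reagents that add atoms: iodine (II)
Why: Oxidative electrophilic aromatic iodination goes to both positions ortho to the hydroxyl because the para position is blocked by bromine; no stereocentre is formed.

**Step 2**
Reactants: 2 4-bromo-2,6-diiodophenol
Product: 4 5-bromo-1,2,3-trimethoxybenzene, via sodium 4-bromo-2,6-dimethoxyphenolate 3 (not isolated)
Conditions: NaOMe (6 equiv), CuI (10 mol%), DMF/MeOH 3:1, 85 °C; then MeI (8 equiv), 40 °C
Reagents that add atoms: sodium methoxide ([Na+].[O-]C); iodomethane (CI)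
Why: Ullmann-type CuI-catalysed methoxylation replaces the two aryl iodides ortho to the phenoxide much faster than the aryl bromide at this temperature, and the phenoxide is then O-methylated in the same flask (Williamson ether synthesis).

**Step 3**
Reactants: 4 5-bromo-1,2,3-trimethoxybenzene; 5 (R)-2-methyloxirane
Product: 7 (R)-1-(3,4,5-trimethoxyphenyl)propan-2-ol, via (3,4,5-trimethoxyphenyl)magnesium bromide 6 (not isolated)
Conditions: Mg, THF, 65 °C; CuI (10 mol%), 5 (1.3 equiv), −30 to 0 °C; 1 M HCl
Reagents that add atoms: none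
Why: Grignard formation followed by CuI-catalysed SN2 opening of the epoxide at its CH2 carbon leaves the stereocentre of 5 untouched, so the carbinol carbon (the future C2–O1) is (R).

**Step 4**
Reactants: 7 (R)-1-(3,4,5-trimethoxyphenyl)propan-2-ol; 8 (E)-3-chloroprop-2-enoic acid
Product: 10 (R)-1-(3,4,5-trimethoxyphenyl)propan-2-yl (E)-3-chloroprop-2-enoate, via (E)-3-chloroprop-2-enoyl chloride 9 (not isolated)
Conditions: 8, (COCl)2, DMF (cat.), CH2Cl2, 0 to 25 °C; then 7, 2,6-lutidine, CH2Cl2, −20 to 0 °C
Reagents that add atoms: none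
Why: O-acylation of the secondary alcohol by the acid chloride, with hindered 2,6-lutidine taking up HCl without adding to the β-chloroacrylate; the C2–O bond is not broken, so the configuration is retained.

**Step 5 (key step)**
Reactants: 10 (R)-1-(3,4,5-trimethoxyphenyl)propan-2-yl (E)-3-chloroprop-2-enoate
Product: 12 (4S,5R)-5-methyl-3-methylidene-4-(3,4,5-trimethoxyphenyl)oxolan-2-one, via chloromethyl lactone 11 (not isolated)
Conditions: 3,6-di-tert-butyl-9-mesityl-10-phenylacridinium tetrafluoroborate (5 mol%), 2,4,6-triisopropylbenzenethiol (20 mol%), 2,6-lutidine (0.5 equiv), ClCH2CH2Cl (0.05 M), 450 nm LEDs, 25 °C, argon; then DBU (1.5 equiv), 0 °C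
Reagents that add atoms: none
Why: Proposed new method: the excited acridinium (about +2.0 V vs SCE) oxidises the trimethoxyarene (about +1.35 V) to its radical cation, whose benzylic C–H (para to the central methoxy group) is acidic enough for 2,6-lutidine to remove, and the resulting β-acyloxy benzylic radical closes 5-exo-trig onto the acrylate α-carbon with aryl and methyl trans on the forming ring (this sets C3 and makes the C3–C3a bond), the α-chloro radical takes a hydrogen atom from the thiol, the thiyl radical reoxidises the acridine radical, premature hydrogen transfer to the benzylic radical only returns 10, and DBU then removes HCl (E1cB) to give the α-methylene lactone; the closest known reactions are the acridinium-catalysed polar radical crossover cycloaddition of β-methylstyrenes with unsaturated acids to γ-butyrolactones (same radical intermediate) and photoinduced-electron-transfer benzylic C–H functionalisation of methoxyarenes.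

**Step 6**
Reactants: 13 1,3-dimethoxypropan-2-one
Product: 14 1,3-dimethoxypropan-2-one N,N-dimethylhydrazone
Conditions: Me2NNH2 (1.5 equiv), AcOH (cat.), EtOH, 78 °C
Reagents that add atoms: 1,1-dimethylhydrazine (CN(C)N)
Why: Condensation of the symmetrical ketone with the hydrazine gives the hydrazone, which masks the ketone as a non-acidic aza-enolate precursor; no regiochemical or stereochemical issue arises.

**Step 7**
Reactants: 12 (4S,5R)-5-methyl-3-methylidene-4-(3,4,5-trimethoxyphenyl)oxolan-2-one; 14 1,3-dimethoxypropan-2-one N,N-dimethylhydrazone; 15 allyl bromide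
Product: 18 (3R,4S,5R)-3-allyl-3-[3-(2,2-dimethylhydrazinylidene)-2,4-dimethoxybutyl]-5-methyl-4-(3,4,5-trimethoxyphenyl)oxolan-2-one (epimers at the side-chain methoxy carbon), via lithium aza-enolate 16 (not isolated), via lithium lactone enolate 17 (not isolated)
Conditions: 14, LiN(iPr)2 (1.05 equiv), THF, 0 °C; 12, −78 °C; then 15 (1.5 equiv), DMPU, −78 to −30 °C
Reagents that add atoms: none
Why: Michael addition of the hydrazone aza-enolate to the exo-methylene lactone forms C4–C5 and leaves a lactone enolate that the non-acidic hydrazone cannot quench, so allyl bromide C-alkylates it on the face opposite the neighbouring C3 aryl group, which sets the quaternary C3a (allyl trans to aryl); C5 forms as an epimer mixture that is corrected in step 9.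

**Step 8**
Reactants: 18 (3R,4S,5R)-3-allyl-3-[3-(2,2-dimethylhydrazinylidene)-2,4-dimethoxybutyl]-5-methyl-4-(3,4,5-trimethoxyphenyl)oxolan-2-one
Product: 21 (2R,3S,3aR)-3a-allyl-5,7-dimethoxy-2-methyl-3-(3,4,5-trimethoxyphenyl)-3,3a,4,5-tetrahydrobenzofuran-6(2H)-one (C5 epimer mixture), via cyclised keto hydrazone 19 (not isolated), via hydroxy dione 20 (not isolated)
Conditions: LiN(iPr)2 (2.2 equiv), THF, −78 to 0 °C; then 3 M aq. HCl, THF, 25 °C
Reagents that add atoms: water (O)
Why: Intramolecular Claisen-type acylation (aza-Dieckmann condensation) of the C7 aza-enolate by the lactone carbonyl closes six-membered ring B and is pulled forward by deprotonation of the β-keto hydrazone, then aqueous acid hydrolyses the hydrazone to the C6 ketone and the freed C2 hydroxyl adds to the C7a carbonyl and dehydrates toward C7 (cyclodehydration to the vinylogous ester), with C2, C3 and C3a untouched and C5 left as an equilibrated mixture.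

**Step 9**
Reactants: 21 (2R,3S,3aR)-3a-allyl-5,7-dimethoxy-2-methyl-3-(3,4,5-trimethoxyphenyl)-3,3a,4,5-tetrahydrobenzofuran-6(2H)-one (C5 epimer mixture)
Product: 23 (2R,3S,3aR,5S)-3a-allyl-5,7-dimethoxy-2-methyl-3-(3,4,5-trimethoxyphenyl)-3,3a,4,5-tetrahydrobenzofuran-6(2H)-one, via lithium C5 enolate 22 (not isolated)
Conditions: LiN(SiMe3)2 (1.1 equiv), THF, −78 °C; then 2,6-di-tert-butyl-4-methylphenol (3 equiv), THF, −78 °C; H2O
Reagents that add atoms: none
Why: Kinetic diastereoselective protonation: C5 is the only enolisable position, and the bulky phenol protonates the enolate on the face opposite the pseudo-axial C3a allyl group, which places the C5 methoxy group cis to allyl (5S).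

**Compound list**
1 | 4-bromophenol | Oc1ccc(Br)cc1 | starting material
2 | 4-bromo-2,6-diiodophenol | Oc1c(I)cc(Br)cc1I | intermediate
3 | sodium 4-bromo-2,6-dimethoxyphenolate (not isolated) | [Na+].[O-]c1c(OC)cc(Br)cc1OC | intermediate
4 | 5-bromo-1,2,3-trimethoxybenzene | COc1cc(Br)cc(OC)c1OC | intermediate
5 | (R)-2-methyloxirane | C[C@@H]1CO1 | starting material
6 | (3,4,5-trimethoxyphenyl)magnesium bromide (not isolated) | COc1cc([Mg]Br)cc(OC)c1OC | intermediate
7 | (R)-1-(3,4,5-trimethoxyphenyl)propan-2-ol | C[C@@H](O)Cc1cc(OC)c(OC)c(OC)c1 | intermediate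
8 | (E)-3-chloroprop-2-enoic acid | OC(=O)/C=C/Cl | starting material
9 | (E)-3-chloroprop-2-enoyl chloride (not isolated) | ClC(=O)/C=C/Cl | intermediate
10 | (R)-1-(3,4,5-trimethoxyphenyl)propan-2-yl (E)-3-chloroprop-2-enoate | C[C@@H](OC(=O)/C=C/Cl)Cc1cc(OC)c(OC)c(OC)c1 | intermediate
11 | (3S,4R,5R)-3-(chloromethyl)-5-methyl-4-(3,4,5-trimethoxyphenyl)oxolan-2-one (not isolated) | O=C1O[C@H](C)[C@@H](c2cc(OC)c(OC)c(OC)c2)[C@@H]1CCl | intermediate
12 | (4S,5R)-5-methyl-3-methylidene-4-(3,4,5-trimethoxyphenyl)oxolan-2-one | O=C1O[C@H](C)[C@@H](c2cc(OC)c(OC)c(OC)c2)C1=C | intermediate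
13 | 1,3-dimethoxypropan-2-one | COCC(=O)COC | starting material
14 | 1,3-dimethoxypropan-2-one N,N-dimethylhydrazone | COCC(COC)=NN(C)C | intermediate
15 | allyl bromide (3-bromoprop-1-ene) | C=CCBr | starting material
16 | lithium 1-(1,3-dimethoxyprop-1-en-2-yl)-2,2-dimethylhydrazin-1-ide (not isolated) | [Li+].COC=C(COC)[N-]N(C)C | intermediate
17 | lithium (4S,5R)-3-[3-(2,2-dimethylhydrazinylidene)-2,4-dimethoxybutyl]-5-methyl-4-(3,4,5-trimethoxyphenyl)-4,5-dihydrofuran-2-olate (not isolated) | [Li+].[O-]C1=C(CC(OC)C(COC)=NN(C)C)[C@H](c2cc(OC)c(OC)c(OC)c2)[C@@H](C)O1 | intermediate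
18 | (3R,4S,5R)-3-allyl-3-[3-(2,2-dimethylhydrazinylidene)-2,4-dimethoxybutyl]-5-methyl-4-(3,4,5-trimethoxyphenyl)oxolan-2-one (epimers at the side-chain methoxy carbon) | O=C1O[C@H](C)[C@@H](c2cc(OC)c(OC)c(OC)c2)[C@@]1(CC=C)CC(OC)C(COC)=NN(C)C | intermediate
19 | (6R)-6-allyl-3-(2,2-dimethylhydrazinylidene)-6-[(1S,2R)-2-hydroxy-1-(3,4,5-trimethoxyphenyl)propyl]-2,4-dimethoxycyclohexan-1-one (not isolated) | C=CC[C@@]1(CC(OC)C(=NN(C)C)C(OC)C1=O)[C@H](c2cc(OC)c(OC)c(OC)c2)[C@@H](C)O | intermediate
20 | (4R)-4-allyl-4-[(1S,2R)-2-hydroxy-1-(3,4,5-trimethoxyphenyl)propyl]-2,6-dimethoxycyclohexane-1,3-dione (not isolated) | C=CC[C@@]1(CC(OC)C(=O)C(OC)C1=O)[C@H](c2cc(OC)c(OC)c(OC)c2)[C@@H](C)O | intermediate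
21 | (2R,3S,3aR)-3a-allyl-5,7-dimethoxy-2-methyl-3-(3,4,5-trimethoxyphenyl)-3,3a,4,5-tetrahydrobenzofuran-6(2H)-one, C5 epimer mixture | C=CC[C@]12CC(OC)C(=O)C(OC)=C1O[C@H](C)[C@H]2c1cc(OC)c(OC)c(OC)c1 | intermediate
22 | lithium (2R,3S,3aR)-3a-allyl-5,7-dimethoxy-2-methyl-3-(3,4,5-trimethoxyphenyl)-2,3,3a,4-tetrahydrobenzofuran-6-olate (not isolated) | [Li+].C=CC[C@]12CC(OC)=C([O-])C(OC)=C1O[C@H](C)[C@H]2c1cc(OC)c(OC)c(OC)c1 | intermediate
23 | (2R,3S,3aR,5S)-3a-allyl-5,7-dimethoxy-2-methyl-3-(3,4,5-trimethoxyphenyl)-3,3a,4,5-tetrahydrobenzofuran-6(2H)-one | C=CC[C@]12C[C@H](OC)C(=O)C(OC)=C1O[C@H](C)[C@H]2c1cc(OC)c(OC)c(OC)c1 | target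

**Totals**
Total step count: 9. Longest linear sequence: 8 steps (steps 1, 2, 3, 4, 5, 7, 8, 9; step 6 is a one-step side branch).

**Steps most likely to fail, with fallbacks**

Step 5 is the least certain. The benzylic deprotonation of the arene radical cation may be inefficient, the ring closure across the ester link may be slow, and 6-endo attack at the chlorine-bearing carbon with loss of chlorine is a possible competitor. The fallback abandons the radical closure, sets out from 4 and comes back at 12. The Grignard reagent 6 made from 4 is added (CuBr·SMe2 cat., Me3SiCl, THF, −78 °C) to bought (R)-5-methylfuran-2(5H)-one, anti to the methyl group, to give the trans lactone (4R,5R)-5-methyl-4-(3,4,5-trimethoxyphenyl)oxolan-2-one F1. This is formylated (NaH, HCO2Et, THF) to the sodium enolate of the α-formyl lactone, sodium [(4S,5R)-5-methyl-2-oxo-4-(3,4,5-trimethoxyphenyl)oxolan-3-ylidene]methanolate F2, and treatment with aqueous formaldehyde (deformylative methylenation) gives 12.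

Step 8 may fail because the aza-enolate has to acylate a lactone carbonyl flanked by the quaternary C3a, and hydrolysis of the cyclised hydrazone may lag. The fallback sets out from 18 and comes back at 21. The hydrazone is hydrolysed first (aqueous oxalic acid, Et2O, 25 °C) to the keto lactone (3R,4S,5R)-3-allyl-3-(2,4-dimethoxy-3-oxobutyl)-5-methyl-4-(3,4,5-trimethoxyphenyl)oxolan-2-one F3. Ring B is then closed by the classical thermodynamically driven Claisen condensation of the free ketone (KOtBu, tBuOH/THF, 25 to 60 °C; the 5-oxo ester to cyclohexane-1,3-dione closure, driven by the dione enolate), and p-TsOH in toluene at 80 °C effects the cyclodehydration to 21.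

Step 9 may give poor facial selectivity, since a proton is small and the equilibrium position between the C5 epimers is not known. The fallback replaces substrate control by reagent control, sets out from 21 and comes back at 23. The enolate is trapped and isolated as the silyl enol ether (2R,3S,3aR)-3a-allyl-5,7-dimethoxy-2-methyl-3-(3,4,5-trimethoxyphenyl)-6-(trimethylsilyloxy)-2,3,3a,4-tetrahydrobenzofuran F4 (LiN(SiMe3)2, Me3SiCl, THF, −78 °C). It is then protonated at −78 °C in toluene with the SnCl4 complex of enantiopure 2′-methoxy-1,1′-binaphthalen-2-ol, using whichever antipode of the acid is matched with the substrate, to give 23.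

**Further compounds**
F1 | step 5 | (4R,5R)-5-methyl-4-(3,4,5-trimethoxyphenyl)oxolan-2-one | O=C1O[C@H](C)[C@@H](c2cc(OC)c(OC)c(OC)c2)C1
F2 | step 5 | sodium [(4S,5R)-5-methyl-2-oxo-4-(3,4,5-trimethoxyphenyl)oxolan-3-ylidene]methanolate | O=C1O[C@H](C)[C@@H](c2cc(OC)c(OC)c(OC)c2)C1=C[O-].[Na+]
F3 | step 8 | (3R,4S,5R)-3-allyl-3-(2,4-dimethoxy-3-oxobutyl)-5-methyl-4-(3,4,5-trimethoxyphenyl)oxolan-2-one | O=C1O[C@H](C)[C@@H](c2cc(OC)c(OC)c(OC)c2)[C@@]1(CC=C)CC(OC)C(=O)COC
F4 | step 9 | (2R,3S,3aR)-3a-allyl-5,7-dimethoxy-2-methyl-3-(3,4,5-trimethoxyphenyl)-6-(trimethylsilyloxy)-2,3,3a,4-tetrahydrobenzofuran | C=CC[C@]12CC(OC)=C(O[Si](C)(C)C)C(OC)=C1O[C@H](C)[C@H]2c1cc(OC)c(OC)c(OC)c1
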